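**Retrosynthetic overview**

1. The strategy rests on ring B (C5–C10): it lies between the methyl-bearing quaternary carbons C8 and C10, whose methyls are syn across C9–H, and it carries the C6 oxygen 1,3 to both; this is the pattern left by a 2-silyloxydiene adding endo to the methyl-substituted double bond of a quinone.
2. Late disconnections: O–C5′ (intramolecular oxa-Michael closing the tetrahydrofuran of the spiro 6-oxabicyclo[3.2.1]octanone) and C13–C1′ (alkenylcerium from an enantiopure bromocyclohexadiene-cis-diol building block added to a 13-ketone).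
3. Ring C of the cycloadduct is trimmed to that 13-ketone by hydride reduction, 1,3-carbonyl transposition and removal of O14; the same hydride step sets the axial C6 alcohol.
4. Ring A is disconnected at C4–C5 (SN1 alkylation of the C5 enol silane by a C4 tertiary chloride, carried in the diene in place of the prenyl double bond); C7–C8 and C9–C10 go back to diene plus quinone.
5. Order of ring formation: ring C (quinone) and the cyclohexanone ring (arene cis-diol) are bought as rings; ring B (step 8), ring A (step 9), tetrahydrofuran ring (step 24).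

Key step: step 8

**Remarks on the chemistry (one line each)**

- Numbering: C1–C14 for rings A (C1–C5, C10), B (C5–C10) and C (C8, C9, C11–C14); the cyclohexanone ring is C1′ (bonded to C13), C2′ (CH2), C3′ (C=O), C4′ (CHMe), C5′ (CH–O ether), C6′ (CHOH).
- (1S,2S)-3-Bromocyclohexa-3,5-diene-1,2-diol (the cis-dihydrodiol of bromobenzene) is taken as a commercial building block; its two carbinol centres have the configuration needed at C5′ and C6′.
- The diene carries the chain terminus as a tertiary chloride so that the C4 cation can later be generated by a Lewis acid without protonating the enol silane.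

**Route**

Step 1
Reactants: 1 geranyl acetate
Product: 2 (2E)-7-chloro-3,7-dimethyloct-2-en-1-yl acetate
Conditions: HCl (g, 1.05 equiv), CH2Cl2, −40 → −20 °C
Reagents that add atoms: hydrogen chloride, SMILES Cl
Why: Markovnikov hydrochlorination; the distal trisubstituted alkene protonates faster than the 2,3-alkene, which is deactivated by the allylic acetoxy group, so the tertiary chloride should form at C7 only.

Step 2
Reactants: 2 (2E)-7-chloro-3,7-dimethyloct-2-en-1-yl acetate
Product: 3 (2E)-7-chloro-3,7-dimethyloct-2-en-1-ol
Conditions: K2CO3 (cat.), MeOH, 0 °C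
Reagents that add atoms: none
Why: Base-catalysed transesterification frees the allylic alcohol at a temperature at which the tertiary chloride neither solvolyses nor eliminates.

Step 3
Reactants: 3 (2E)-7-chloro-3,7-dimethyloct-2-en-1-ol
Product: 4 (2E)-7-chloro-3,7-dimethyloct-2-enal
Conditions: MnO2, CH2Cl2, 23 °C
Reagents that add atoms: none
Why: MnO2 allylic oxidation is selective for the allylic alcohol and keeps the E geometry.

Step 4
Reactants: 4 (2E)-7-chloro-3,7-dimethyloct-2-enal
Product: 5 (3E)-8-chloro-4,8-dimethylnon-3-en-2-ol (racemic at C2)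
Conditions: MeMgBr, THF, −78 °C; aq NH4Cl
Reagents that add atoms: methylmagnesium bromide, SMILES C[Mg]Br
Why: Grignard 1,2-addition to the enal; the tertiary chloride is inert at −78 °C and the new carbinol centre is removed in the next step.

Step 5
Reactants: 5 (3E)-8-chloro-4,8-dimethylnon-3-en-2-ol
Product: 6 (3E)-8-chloro-4,8-dimethylnon-3-en-2-one
Conditions: MnO2, CH2Cl2, 23 °C
Reagents that add atoms: none
Why: MnO2 allylic oxidation gives the E-enone without acid or base that could scramble the trisubstituted double bond.

Step 6
Reactants: 6 (3E)-8-chloro-4,8-dimethylnon-3-en-2-one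
Product: 8 (3E)-2-(tert-butyldimethylsilyloxy)-8-chloro-4,8-dimethylnona-1,3-diene, via lithium dienolate 7 (not isolated)
Conditions: LiN(i-Pr)2, THF, −78 °C; t-BuMe2SiCl, DMPU, −78 → 0 °C
Reagents that add atoms: tert-butyldimethylsilyl chloride, SMILES CC(C)(C)[Si](C)(C)Cl
Why: Kinetic deprotonation of the methyl ketone gives the cross-conjugated enolate, and O-silylation delivers the 2-silyloxydiene with the E double bond intact (methyl inside, chain outside).

Step 7
Reactants: 9 2-methoxy-6-methylphenol
Product: 10 2-methoxy-6-methyl-1,4-benzoquinone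
Conditions: (KSO3)2NO, KH2PO4, H2O–acetone, 0 → 23 °C
Reagents that add atoms: potassium nitrosodisulfonate, SMILES [K+].[K+].[O]N(S(=O)(=O)[O-])S(=O)(=O)[O-]
Why: Nitrosodisulfonate radical oxidation of a phenol with a free para position gives the para-quinone.

Step 8
Reactants: 8 (3E)-2-(tert-butyldimethylsilyloxy)-8-chloro-4,8-dimethylnona-1,3-diene; 10 2-methoxy-6-methyl-1,4-benzoquinone
Product: 11 endo cycloadduct: cis-fused B/C enedione with C5=C6 silyl enol ether (8-Me, 9-H and 10-Me all cis; 4-chloro-4-methylpentyl chain on C10)
Conditions: oxazaborolidinium triflimide (20 mol %) made from α,α-diphenylprolinol (whichever enantiomer gives 11), o-tolylboronic acid (as boroxine) and HNTf2; CH2Cl2, −78 → −40 °C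
Reagents that add atoms: none
Why: The cationic boron Lewis acid binds the C4 carbonyl of quinone 10 (the more basic, vinylogous-ester carbonyl, flanked by C–H on both sides), so the C5=C6 double bond is activated with the methyl-bearing carbon as β-terminus while the methoxy-bearing double bond stays inert; the diene then adds in a concerted, asynchronous [4+2] in which its nucleophilic CH2 terminus (C7) bonds to that carbon (future C8) and C10 closes onto the α-carbon (future C9). The closest known reaction type is the oxazaborolidinium-catalysed Diels–Alder reaction of 2-silyloxy-1,3-dienes with substituted 1,4-benzoquinones, together with Lewis-acid Diels–Alder reactions of 4,4-disubstituted 2-silyloxydienes. Ring B is closed by intermolecular [4+2] annulation onto the existing quinone ring (ring C), both bonds forming on one quinone face, which makes the C8 methyl and C9–H cis. C10 is set by the endo transition state together with the E geometry of the diene: the inside methyl ends up cis to the C8 methyl and the outside chain (future ring A) trans. The absolute configuration of C8, C9 and C10 comes from the catalyst, whose aryl group shields one face of the bound quinone; the catalyst enantiomer is chosen to expose the face that leads to 11. The step needs regio-, site-, endo- and face-selectivity, secured in turn by the site of coordination and the polarity of the diene, by the deactivating methoxy group, by secondary overlap with the quinone carbonyls and by the chiral boron cation.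

Step 9
Reactants: 11 endo cycloadduct
Product: 12 tricyclic 13-methoxy-12-ene-6,11,14-trione as the 5-epi-9-epi isomer (cis A/B and cis B/C)
Conditions: TiCl4 (1.5 equiv), CH2Cl2, −78 °C; aq NaHCO3
Reagents that add atoms: none
Why: Lewis-acid SN1 α-tert-alkylation of a silyl enol ether: TiCl4 ionises the tertiary chloride and C5 of the enol silane captures the C4 cation in a six-membered closure of ring A; the half-chair of ring B forces the new bond anti to the C10 methyl, so C5 should form cis-fused and is corrected in step 10.

Step 10
Reactants: 12 5-epi-9-epi tricyclic trione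
Product: 13 trans-anti-trans tricyclic 13-methoxy-12-ene-6,11,14-trione
Conditions: NaOMe, MeOH–THF, 23 → 50 °C, Ar
Reagents that add atoms: none
Why: Enolisation–reprotonation: C5 (α to the C6 ketone) should equilibrate to the trans-decalone, and the C9 enolate (α to C11=O) is protonated from the face opposite the two axial methyls on C8 and C10, giving the trans B/C fusion found in base-stable 11-oxo-12-ene triterpenoids.

Step 11
Reactants: 13 trans-anti-trans tricyclic trione
Product: 15 tricyclic 6,14-dihydroxy-11-en-13-one, via 6,11,14-triol 14 (not isolated)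
Conditions: LiAlH4, THF, −78 → 0 °C; then 1 M aq HCl–THF, 23 °C
Reagents that add atoms: water, SMILES O
Why: Hydride 1,2-reduction of all three ketones followed by acid-induced 1,3-carbonyl transposition (Stork–Danheiser type: the C11 allylic alcohol ionises with enol-ether assistance and water enters at C13); hydride reaches C6 only from the equatorial direction, away from the axial methyls, so the C6 alcohol is axial and syn to them as required.

Step 12
Reactants: 15 tricyclic 6,14-dihydroxy-11-en-13-one
Product: 16 tricyclic 6,14-diacetoxy-11-en-13-one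
Conditions: Ac2O, DMAP, Et3N, CH2Cl2, 23 → 40 °C
Reagents that add atoms: acetic anhydride, SMILES CC(=O)OC(C)=O
Why: DMAP-catalysed acylation installs the hindered axial C6 acetate of the target and at the same time turns the C14 hydroxyl into a leaving group α to the ketone.

Step 13
Reactants: 16 tricyclic 6,14-diacetoxy-11-en-13-one
Product: 17 tricyclic 6,14-diacetoxy-13-ketone
Conditions: H2 (1 atm), Pd/C, EtOAc, 23 °C
Reagents that add atoms: none
Why: Heterogeneous hydrogenation of the disubstituted enone double bond leaves C11 and C12 as methylenes and removes the γ-acidity at C9.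

Step 14
Reactants: 17 tricyclic 6,14-diacetoxy-13-ketone
Product: 18 tricyclic 6-acetoxy-13-ketone
Conditions: SmI2 (2.2 equiv), THF–MeOH, −78 °C
Reagents that add atoms: none
Why: SmI2 reductive cleavage of an α-acetoxy ketone removes the C14 oxygen through the ketyl, while the isolated C6 acetate is not reduced.

Step 15
Reactants: 19 (1S,2S)-3-bromocyclohexa-3,5-diene-1,2-diol
Product: 20 (3aS,7aS)-4-bromo-2,2-dimethyl-3a,7a-dihydro-1,3-benzodioxole
Conditions: 2,2-dimethoxypropane, TsOH (cat.), acetone, 0 °C
Reagents that add atoms: 2,2-dimethoxypropane, SMILES COC(C)(C)OC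
Why: Acid-catalysed transketalisation protects the cis-diol (C5′–O and C6′–O) as the acetonide.

Step 16
Reactants: 20 bromodiene acetonide
Product: 21 C3′–C4′ epoxide of 20, anti to the dioxolane
Conditions: 3-chloroperoxybenzoic acid, NaHCO3, CH2Cl2, 0 °C
Reagents that add atoms: 3-chloroperoxybenzoic acid, SMILES OOC(=O)c1cccc(Cl)c1
Why: Peracid epoxidation takes the electron-richer distal double bond (the bromoalkene is deactivated) from the face opposite the dioxolane.

Step 17
Reactants: 21 vinyl epoxide
Product: 22 C3′ benzyl ether C4′ alcohol (benzyloxy cis to the dioxolane oxygens; hydroxyl trans)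
Conditions: BnOH, BF3·OEt2 (cat.), CH2Cl2, −40 °C
Reagents that add atoms: benzyl alcohol, SMILES OCc1ccccc1
Why: Lewis-acid-catalysed opening of the vinyl epoxide by the alcohol at the allylic carbon C3′ with inversion, the usual regiochemistry for this class of diene epoxides.

Step 18
Reactants: 22 benzyl ether alcohol
Product: 23 C4′ ketone
Conditions: Dess–Martin periodinane, NaHCO3, CH2Cl2, 23 °C
Reagents that add atoms: none
Why: Dess–Martin oxidation of the secondary alcohol under buffered, non-enolising conditions.

Step 19
Reactants: 23 C4′ ketone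
Product: 24 alkenyl bromide with exocyclic C4′ methylene
Conditions: Zn, CH2Br2, TiCl4, THF–CH2Cl2, 0 → 23 °C
Reagents that add atoms: dibromomethane, SMILES BrCBr
Why: Takai–Lombardo methylenation is non-basic, so the α-alkoxy allylic centre C3′ is not enolised and the acetonide is kept; the methylene carbon becomes the C4′ methyl.

Step 20
Reactants: 24 alkenyl bromide; 18 tricyclic 6-acetoxy-13-ketone
Product: 27 C13 tertiary alcohol bearing the cyclohexadienyl fragment (C13–OH axial and syn to the C8 methyl), via alkenyllithium 25 (not isolated), via alkenylcerium dichloride 26 (not isolated)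
Conditions: t-BuLi (2.1 equiv), THF, −78 °C; CeCl3 (anhydrous), −78 °C; then 18, −78 → −40 °C; aq NH4Cl
Reagents that add atoms: none
Why: Halogen–lithium exchange, transmetalation and organocerium 1,2-addition to the ketone; the low basicity and ester tolerance of the cerium reagent spare the enolisable ketone and the hindered acetate, and equatorial attack (the axial path is blocked by the syn-axial C8 methyl) places the C13 oxygen axial as in the target.

Step 21
Reactants: 27 C13 tertiary alcohol
Product: 28 saturated carbinol (C1′–H anti to the three oxygens so that C13 is cis to C6′–O; C4′ methyl)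
Conditions: H2 (4 atm), PtO2, EtOAc, 23 °C
Reagents that add atoms: none
Why: Heterogeneous hydrogenation adds hydrogen to the ring alkene and the exocyclic methylene from the face opposite the dioxolane and the benzyloxy group, which sets C1′ with the C13 substituent cis to the C6′ oxygen; platinum is chosen to limit hydrogenolysis of the allylic C–O bonds.

Step 22
Reactants: 28 saturated carbinol
Product: 29 C3′ alcohol
Conditions: H2 (1 atm), Pd(OH)2/C, EtOH, 23 °C
Reagents that add atoms: none
Why: Hydrogenolysis of the benzyl ether, which is no longer allylic, leaves the acetonide, the acetate and the tertiary alcohol intact.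

Step 23
Reactants: 29 C3′ alcohol
Product: 30 C3′ ketone
Conditions: Dess–Martin periodinane, NaHCO3, CH2Cl2, 23 °C
Reagents that add atoms: none
Why: Dess–Martin oxidation of the only secondary alcohol; the tertiary C13 alcohol cannot be oxidised.

Step 24
Reactants: 30 C3′ ketone
Product: 32 CNP0188572.2 (target), via hydroxy enone 31 (not isolated)
Conditions: DBU, toluene, 23 → 60 °C
Reagents that add atoms: none
Why: E1cB β-elimination of the acetonide oxygen at C5′ (acetone is lost and C6′–OH freed) gives the 4-hydroxy-2-methylcyclohexenone, and the cis C13 hydroxyl then closes the tetrahydrofuran by 5-exo-trig oxa-Michael addition to C5′; C5′ is fixed by the bridging geometry and the C4′ methyl settles equatorial by reversible protonation.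

**Compound list**

1 | geranyl acetate | CC(=O)OC/C=C(\C)CCC=C(C)C | starting material
2 | (2E)-7-chloro-3,7-dimethyloct-2-en-1-yl acetate | CC(=O)OC/C=C(\C)CCCC(C)(C)Cl | intermediate
3 | (2E)-7-chloro-3,7-dimethyloct-2-en-1-ol | OC/C=C(\C)CCCC(C)(C)Cl | intermediate
4 | (2E)-7-chloro-3,7-dimethyloct-2-enal | O=C/C=C(\C)CCCC(C)(C)Cl | intermediate
5 | (3E)-8-chloro-4,8-dimethylnon-3-en-2-ol (racemic at C2) | CC(O)/C=C(\C)CCCC(C)(C)Cl | intermediate
6 | (3E)-8-chloro-4,8-dimethylnon-3-en-2-one | CC(=O)/C=C(\C)CCCC(C)(C)Cl | intermediate
7 | lithium (3E)-8-chloro-4,8-dimethylnona-1,3-dien-2-olate | [Li]OC(=C)/C=C(\C)CCCC(C)(C)Cl | intermediate (not isolated)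
8 | (3E)-2-(tert-butyldimethylsilyloxy)-8-chloro-4,8-dimethylnona-1,3-diene | C=C(O[Si](C)(C)C(C)(C)C)/C=C(\C)CCCC(C)(C)Cl | intermediate
9 | 2-methoxy-6-methylphenol | COc1cccc(C)c1O | starting material
10 | 2-methoxy-6-methyl-1,4-benzoquinone | COC1=CC(=O)C=C(C)C1=O | intermediate
11 | endo cycloadduct, cis-fused B/C, C5=C6 silyl enol ether, 8-Me/9-H/10-Me all cis | CC(C)(Cl)CCC[C@]1(C)C=C(O[Si](C)(C)C(C)(C)C)C[C@]2(C)C(=O)C(OC)=CC(=O)[C@H]12 | intermediate
12 | 5-epi-9-epi tricyclic 13-methoxy-12-ene-6,11,14-trione (cis A/B, cis B/C) | O=C1C[C@]2(C)C(=O)C(OC)=CC(=O)[C@@H]2[C@]2(C)CCCC(C)(C)[C@H]12 | intermediate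
13 | trans-anti-trans tricyclic 13-methoxy-12-ene-6,11,14-trione | O=C1C[C@]2(C)C(=O)C(OC)=CC(=O)[C@H]2[C@]2(C)CCCC(C)(C)[C@@H]12 | intermediate
14 | 13-methoxy-12-ene-6,11,14-triol (6-OH axial; C11 and C14 not assigned) | O[C@H]1C[C@]2(C)C(O)C(OC)=CC(O)[C@H]2[C@]2(C)CCCC(C)(C)[C@@H]12 | intermediate (not isolated)
15 | 6,14-dihydroxy-11-en-13-one (C14 not assigned) | O[C@H]1C[C@]2(C)C(O)C(=O)C=C[C@H]2[C@]2(C)CCCC(C)(C)[C@@H]12 | intermediate
16 | 6,14-diacetoxy-11-en-13-one | CC(=O)O[C@H]1C[C@]2(C)C(OC(C)=O)C(=O)C=C[C@H]2[C@]2(C)CCCC(C)(C)[C@@H]12 | intermediate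
17 | 6,14-diacetoxy-13-ketone | CC(=O)O[C@H]1C[C@]2(C)C(OC(C)=O)C(=O)CC[C@H]2[C@]2(C)CCCC(C)(C)[C@@H]12 | intermediate
18 | 6-acetoxy-13-ketone | CC(=O)O[C@H]1C[C@]2(C)CC(=O)CC[C@H]2[C@]2(C)CCCC(C)(C)[C@@H]12 | intermediate
19 | (1S,2S)-3-bromocyclohexa-3,5-diene-1,2-diol | O[C@@H]1[C@H](O)C(Br)=CC=C1 | starting material
20 | (3aS,7aS)-4-bromo-2,2-dimethyl-3a,7a-dihydro-1,3-benzodioxole | CC2(C)O[C@@H]1[C@H](O2)C(Br)=CC=C1 | intermediate
21 | C3′–C4′ epoxide of 20, anti to the dioxolane | CC2(C)O[C@@H]1[C@H](O2)C(Br)=C[C@H]3O[C@@H]13 | intermediate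
22 | C3′ benzyl ether, C4′ alcohol (trans) | CC2(C)O[C@@H]1[C@H](O2)C(Br)=C[C@H](OCc3ccccc3)[C@H]1O | intermediate
23 | C4′ ketone | CC2(C)O[C@@H]1[C@H](O2)C(Br)=C[C@H](OCc3ccccc3)C1=O | intermediate
24 | alkenyl bromide with C4′ exocyclic methylene | CC2(C)O[C@@H]1[C@H](O2)C(Br)=C[C@H](OCc3ccccc3)C1=C | intermediate
25 | alkenyllithium from 24 | CC2(C)O[C@@H]1[C@H](O2)C([Li])=C[C@H](OCc3ccccc3)C1=C | intermediate (not isolated)
26 | alkenylcerium dichloride from 25 | CC2(C)O[C@@H]1[C@H](O2)C([Ce](Cl)Cl)=C[C@H](OCc3ccccc3)C1=C | intermediate (not isolated)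
27 | C13 tertiary alcohol with cyclohexadienyl fragment | CC(=O)O[C@H]1C[C@]2(C)C[C@@](O)(CC[C@H]2[C@]2(C)CCCC(C)(C)[C@@H]12)C3=C[C@H](OCc4ccccc4)C(=C)[C@@H]4OC(C)(C)O[C@H]34 | intermediate
28 | saturated carbinol (C13 cis to C6′–O; C4′ methyl as expected from anti-face hydrogenation) | CC(=O)O[C@H]1C[C@]2(C)C[C@@](O)(CC[C@H]2[C@]2(C)CCCC(C)(C)[C@@H]12)[C@@H]3C[C@H](OCc4ccccc4)[C@H](C)[C@@H]4OC(C)(C)O[C@H]34 | intermediate
29 | C3′ alcohol | CC(=O)O[C@H]1C[C@]2(C)C[C@@](O)(CC[C@H]2[C@]2(C)CCCC(C)(C)[C@@H]12)[C@@H]3C[C@H](O)[C@H](C)[C@@H]4OC(C)(C)O[C@H]34 | intermediate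
30 | C3′ ketone | CC(=O)O[C@H]1C[C@]2(C)C[C@@](O)(CC[C@H]2[C@]2(C)CCCC(C)(C)[C@@H]12)[C@@H]3CC(=O)[C@H](C)[C@@H]4OC(C)(C)O[C@H]34 | intermediate
31 | hydroxy enone (C13–OH, C6′–OH, C4′=C5′ enone) | CC(=O)O[C@H]1C[C@]2(C)C[C@@](O)(CC[C@H]2[C@]2(C)CCCC(C)(C)[C@@H]12)[C@@H]3CC(=O)C(C)=C[C@@H]3O | intermediate (not isolated)
32 | CNP0188572.2 | CC(=O)O[C@H]1C[C@]2(C)C[C@]3(CC[C@H]2[C@]2(C)CCCC(C)(C)[C@@H]12)O[C@@H]1[C@H](O)[C@H]3CC(=O)[C@@H]1C | target

**Step count**

Total: 24 steps. Longest linear sequence: 18 steps (steps 1–6, 8–14, 20–24); the quinone (step 7) and the bromide 24 (steps 15–19) are side branches.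

**Steps most likely to fail**

Step 8. The cycloaddition has to create two quaternary carbons (C8, C10) with a diene whose inside methyl disfavours the s-cis conformer. The bond formation may stall, may stop after the first C–C bond (Mukaiyama–Michael addition without ring closure), or may need temperatures at which endo and face selectivity erode. The fallback gives up catalytic face control and sets out from 8 and 10. The uncatalysed cycloaddition under high pressure (about 12–15 kbar, CH2Cl2, 23 °C) should give the endo adduct as a racemate, that is 11 together with its enantiomer ent-11 F1. Steps 9 and 10 on the racemate give ent-12 F2 beside 12 and then ent-13 F3 beside 13. The stable trione is resolved by preparative chromatography on a chiral stationary phase, and the route is rejoined at 13.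

Step 10. Removal of the hindered C9 proton may be slow, or the equilibrium at C9 may not lie clearly on the trans side, so that the C5-equilibrated but C9-unchanged isomer 9-epi-13 F4 remains. The fallback replaces equilibrium control by kinetic control and sets out from that material (or its mixture with 13). KN(SiMe3)2 (excess, THF, −78 °C) forms the C9 enolate irreversibly, and inverse addition to AcOH–THF at −78 °C delivers the proton to the face opposite the two axial methyls. This should give the trans B/C isomer, and the route is rejoined at 13.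

Step 21. On the metal surface the allylic C–O bonds (C6′–O, C3′–OBn, C13–OH) may be hydrogenolysed, and the hindered trisubstituted alkene may saturate slowly or with poor face selectivity. The fallback changes from surface hydrogenation to hydrogen-atom transfer in solution and sets out from 27. With Mn(dpm)3 (cat.), PhSiH3 and t-BuOOH in i-PrOH at 23 °C, a hydrogen atom adds to C2′ and to the methylene carbon, and the tertiary radicals at C1′ and C4′ are quenched from the face opposite the dioxolane. No C–O bond is cleaved, no compound outside the list is made (F0), and the route is rejoined at 28.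

Further compounds
F1 | step 8 | ent-11 (enantiomer of cycloadduct 11) | CC(C)(Cl)CCC[C@@]1(C)C=C(O[Si](C)(C)C(C)(C)C)C[C@@]2(C)C(=O)C(OC)=CC(=O)[C@@H]12
F2 | step 8 | ent-12 | O=C1C[C@@]2(C)C(=O)C(OC)=CC(=O)[C@H]2[C@@]2(C)CCCC(C)(C)[C@@H]12
F3 | step 8 | ent-13 | O=C1C[C@@]2(C)C(=O)C(OC)=CC(=O)[C@@H]2[C@@]2(C)CCCC(C)(C)[C@H]12
F4 | step 10 | 9-epi-13 (trans A/B, cis B/C) | O=C1C[C@]2(C)C(=O)C(OC)=CC(=O)[C@@H]2[C@]2(C)CCCC(C)(C)[C@@H]12
F0 | step 21 | none | none
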